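**Retrosynthetic overview**
1. Target 39 comes from global deprotection (fluoride, then hydrogenolysis) of the fully protected lactone 37, which is the deoxygenated form of aldol adduct 35.
2. Key C–C bond: intermolecular aldol addition of the lithium enolate of (S)-β-benzyl-γ-butyrolactone 33 (fragment 1, rings A and B) to dihydrobenzofuran-5-carbaldehyde 16 (fragment 2, rings C and D); it sets the 3,4-trans lactone.
3. The lactone of fragment 1 is built by Evans alkylation of an N-pentenoyl oxazolidinone with benzylic bromide 24, then alkene cleavage and lactol oxidation.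
4. Both fragments come from one phenol, 10, made by chiral-phosphoric-acid-catalysed anti-cinnamylboration of O-benzylvanillin with an (E)-cinnamyl boronate derived from 5-bromo-o-vanillin.
5. Ring order: dihydrobenzofuran (Mitsunobu closure, fragment 2) first, butyrolactone (fragment 1) second; no ring is formed after the aldol.

Assumption: the SMILES is taken at face value (lactone 3S,4S trans; dihydrobenzofuran 2R,3S trans; diol 1S,2S anti); simple reagents are given with SMILES on the reagent line and are not numbered.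

Group names used below: G1 = 4-(benzyloxy)-3-{(1S,2S)-1-[4-(benzyloxy)-3-methoxyphenyl]-1,3-bis[(tert-butyldimethylsilyl)oxy]propan-2-yl}-5-methoxyphenyl; G2 = (2R,3S)-2-[4-(benzyloxy)-3-methoxyphenyl]-3-{[(tert-butyldimethylsilyl)oxy]methyl}-7-methoxy-2,3-dihydro-1-benzofuran-5-yl. TBS = tert-butyldimethylsilyl; (S)-TRIP = (S)-3,3'-bis(2,4,6-triisopropylphenyl)-1,1'-binaphthyl-2,2'-diyl hydrogen phosphate.

**Common intermediate (steps 1–7)**

Step 1
Reactants: 1 5-bromo-2-hydroxy-3-methoxybenzaldehyde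
Product: 2 5-bromo-2-[(tert-butyldimethylsilyl)oxy]-3-methoxybenzaldehyde
Conditions: TBSCl, imidazole, DMF, rt
Reagents that add atoms: tert-butyldimethylsilyl chloride, C[Si](C)(Cl)C(C)(C)C
Why: Imidazole-promoted O-silylation masks the phenol for the olefination and allylation steps and can later be removed with fluoride beside benzyl ethers.

Step 2
Reactants: 2 5-bromo-2-[(tert-butyldimethylsilyl)oxy]-3-methoxybenzaldehyde
Product: 3 ethyl (E)-3-{5-bromo-2-[(tert-butyldimethylsilyl)oxy]-3-methoxyphenyl}prop-2-enoate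
Conditions: (EtO)2P(O)CH2CO2Et, NaH, THF, 0 °C to rt
Reagents that add atoms: triethyl phosphonoacetate, CCOC(=O)CP(=O)(OCC)OCC
Why: Horner–Wadsworth–Emmons olefination of an aryl aldehyde with a stabilised phosphonate gives the (E)-cinnamate selectively.

Step 3
Reactants: 3 ethyl (E)-3-{5-bromo-2-[(tert-butyldimethylsilyl)oxy]-3-methoxyphenyl}prop-2-enoate
Product: 4 (E)-3-{5-bromo-2-[(tert-butyldimethylsilyl)oxy]-3-methoxyphenyl}prop-2-en-1-ol
Conditions: i-Bu2AlH (2.3 equiv), CH2Cl2, −78 °C; aqueous potassium sodium tartrate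
Reagents that add atoms: none
Why: 1,2-Reduction of the conjugated ester by the aluminium hydride at low temperature gives the allylic alcohol and leaves the aryl bromide, silyl ether and alkene geometry untouched.

Step 4
Reactants: 4 (E)-3-{5-bromo-2-[(tert-butyldimethylsilyl)oxy]-3-methoxyphenyl}prop-2-en-1-ol
Product: 5 (E)-3-{5-bromo-2-[(tert-butyldimethylsilyl)oxy]-3-methoxyphenyl}prop-2-en-1-yl acetate
Conditions: Ac2O, pyridine, DMAP (cat.), CH2Cl2, 0 °C to rt
Reagents that add atoms: acetic anhydride, CC(=O)OC(C)=O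
Why: DMAP-catalysed acylation turns the allylic alcohol into a leaving group for π-allyl formation.

Step 5
Reactants: 5 (E)-3-{5-bromo-2-[(tert-butyldimethylsilyl)oxy]-3-methoxyphenyl}prop-2-en-1-yl acetate
Product: 6 2-[(E)-3-{5-bromo-2-[(tert-butyldimethylsilyl)oxy]-3-methoxyphenyl}prop-2-en-1-yl]-4,4,5,5-tetramethyl-1,3,2-dioxaborolane
Conditions: B2pin2 (1.1 equiv), Pd2(dba)3 (2.5 mol %; dba = dibenzylideneacetone), DMSO, 50 °C
Reagents that add atoms: bis(pinacolato)diboron, CC1(C)OB(OC1(C)C)B1OC(C)(C)C(C)(C)O1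
Why: Miyaura allylic borylation proceeds through a π-allylpalladium complex that takes boron at the unhindered terminus to give the linear (E)-allylboronate, while the aryl bromide is inert to ligand-free zerovalent palladium at 50 °C without base.

Step 6
Reactants: 6 2-[(E)-3-{5-bromo-2-[(tert-butyldimethylsilyl)oxy]-3-methoxyphenyl}prop-2-en-1-yl]-4,4,5,5-tetramethyl-1,3,2-dioxaborolane; 7 4-(benzyloxy)-3-methoxybenzaldehyde
Product: 9 (1S,2R)-1-[4-(benzyloxy)-3-methoxyphenyl]-2-{5-bromo-2-[(tert-butyldimethylsilyl)oxy]-3-methoxyphenyl}but-3-en-1-ol, via pinacol borate ester 8 (not isolated)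
Conditions: (S)-TRIP (5 mol %), 4 Å molecular sieves, toluene, −30 to 0 °C; aq. NaHCO3 work-up
Reagents that add atoms: none
Why: Brønsted-acid-catalysed carbonyl allylboration runs through a closed chair (Zimmerman–Traxler) transition state in which the (E)-γ-aryl group is equatorial, so the anti adduct forms, and (S)-TRIP (mirror image of the Re-face-selective (R)-acid) directs attack to the Si face of the aldehyde, setting 1S,2R.

Step 7
Reactants: 9 (1S,2R)-1-[4-(benzyloxy)-3-methoxyphenyl]-2-{5-bromo-2-[(tert-butyldimethylsilyl)oxy]-3-methoxyphenyl}but-3-en-1-ol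
Product: 10 (1S,2R)-1-[4-(benzyloxy)-3-methoxyphenyl]-2-(5-bromo-2-hydroxy-3-methoxyphenyl)but-3-en-1-ol
Conditions: Bu4NF, AcOH (1:1), THF, 0 °C
Reagents that add atoms: none
Why: Fluoride desilylation cleaves the aryl silyl ether quickly, and the acetic acid buffer keeps the phenol and the benzylic carbinol from base-induced side reactions.

**Fragment 2, aldehyde 16 (steps 8–11)**

Step 8
Reactants: 10 (1S,2R)-1-[4-(benzyloxy)-3-methoxyphenyl]-2-(5-bromo-2-hydroxy-3-methoxyphenyl)but-3-en-1-ol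
Product: 11 (2R,3R)-2-[4-(benzyloxy)-3-methoxyphenyl]-5-bromo-3-ethenyl-7-methoxy-2,3-dihydro-1-benzofuran
Conditions: PPh3, DIAD, THF, 0 °C to rt
Reagents that add atoms: none
Why: Intramolecular Mitsunobu etherification displaces the activated benzylic oxygen by the phenol with inversion (1S carbinol becomes C2 R), which gives the 2,3-trans ring, and any ionisation leakage leads to the same, more stable trans isomer.

Step 9
Reactants: 11 (2R,3R)-2-[4-(benzyloxy)-3-methoxyphenyl]-5-bromo-3-ethenyl-7-methoxy-2,3-dihydro-1-benzofuran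
Product: 13 [(2R,3S)-2-[4-(benzyloxy)-3-methoxyphenyl]-5-bromo-7-methoxy-2,3-dihydro-1-benzofuran-3-yl]methanol, via 3-formyl dihydrobenzofuran 12 (not isolated)
Conditions: O3, CH2Cl2/MeOH, −78 °C (stop at first excess); then NaBH4, −78 to 0 °C
Reagents that add atoms: ozone, [O-][O+]=O
Why: Reductive ozonolysis cleaves the monosubstituted alkene far faster than the arenes at −78 °C, and the in situ hydride reduction traps the α-aryl aldehyde before it can epimerise or ring-open, so C3 keeps its configuration.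

Step 10
Reactants: 13 [(2R,3S)-2-[4-(benzyloxy)-3-methoxyphenyl]-5-bromo-7-methoxy-2,3-dihydro-1-benzofuran-3-yl]methanol
Product: 14 G2 bromide, (2R,3S)-2-[4-(benzyloxy)-3-methoxyphenyl]-5-bromo-3-{[(tert-butyldimethylsilyl)oxy]methyl}-7-methoxy-2,3-dihydro-1-benzofuran
Conditions: TBSCl, imidazole, DMF, rt
Reagents that add atoms: tert-butyldimethylsilyl chloride, C[Si](C)(Cl)C(C)(C)C
Why: O-Silylation protects the primary alcohol against the organolithium and enolate steps that follow.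

Step 11
Reactants: 14 G2 bromide
Product: 16 G2-carbaldehyde (fragment 2), via aryllithium 15 (not isolated)
Conditions: n-BuLi (1.1 equiv), THF, −78 °C, 15 min; DMF, −78 to 0 °C; AcOH/H2O
Reagents that add atoms: N,N-dimethylformamide, CN(C)C=O
Why: Bromine–lithium exchange at −78 °C is faster than any deprotonation, and formylation of the aryllithium with DMF (Bouveault-type) gives the aldehyde on hydrolysis.

**Fragment 1, lactone 33 (steps 12–22)**

Step 12
Reactants: 10 (1S,2R)-1-[4-(benzyloxy)-3-methoxyphenyl]-2-(5-bromo-2-hydroxy-3-methoxyphenyl)but-3-en-1-ol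
Product: 17 (1S,2R)-1-[4-(benzyloxy)-3-methoxyphenyl]-2-[2-(benzyloxy)-5-bromo-3-methoxyphenyl]but-3-en-1-ol
Conditions: BnBr, K2CO3, DMF, rt
Reagents that add atoms: benzyl bromide, BrCc1ccccc1
Why: Williamson etherification with carbonate base alkylates the phenol chemoselectively over the secondary alcohol.

Step 13
Reactants: 17 (1S,2R)-1-[4-(benzyloxy)-3-methoxyphenyl]-2-[2-(benzyloxy)-5-bromo-3-methoxyphenyl]but-3-en-1-ol
Product: 19 (1S,2S)-1-[4-(benzyloxy)-3-methoxyphenyl]-2-[2-(benzyloxy)-5-bromo-3-methoxyphenyl]propane-1,3-diol, via β-hydroxy aldehyde 18 (not isolated)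
Conditions: O3, CH2Cl2/MeOH, −78 °C (stop at first excess); then NaBH4, −78 to 0 °C
Reagents that add atoms: ozone, [O-][O+]=O
Why: Reductive ozonolysis turns the vinyl group into the hydroxymethyl group, and reducing the labile β-hydroxy-α-aryl aldehyde in situ preserves both stereocentres set in step 6.

Step 14
Reactants: 19 (1S,2S)-1-[4-(benzyloxy)-3-methoxyphenyl]-2-[2-(benzyloxy)-5-bromo-3-methoxyphenyl]propane-1,3-diol
Product: 20 G1 bromide, (1S,2S)-1-[4-(benzyloxy)-3-methoxyphenyl]-2-[2-(benzyloxy)-5-bromo-3-methoxyphenyl]-1,3-bis[(tert-butyldimethylsilyl)oxy]propane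
Conditions: TBSOTf (2.5 equiv), 2,6-lutidine, CH2Cl2, −78 to 0 °C
Reagents that add atoms: tert-butyldimethylsilyl trifluoromethanesulfonate, C[Si](C)(C(C)(C)C)OS(=O)(=O)C(F)(F)F
Why: Silyl triflate with a hindered base silylates both the primary and the hindered benzylic hydroxyl without ionising the benzylic centre.

Step 15
Reactants: 20 G1 bromide
Product: 22 G1-carbaldehyde, via aryllithium 21 (not isolated)
Conditions: n-BuLi (1.1 equiv), THF, −78 °C, 15 min; DMF, −78 to 0 °C; AcOH/H2O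
Reagents that add atoms: N,N-dimethylformamide, CN(C)C=O
Why: Bromine–lithium exchange followed by formylation with DMF installs the benzylic carbon, and silyl and benzyl ethers tolerate the brief low-temperature organolithium step.

Step 16
Reactants: 22 G1-carbaldehyde
Product: 23 G1-methanol
Conditions: NaBH4, THF/MeOH, 0 °C
Reagents that add atoms: none
Why: Borohydride reduction of an aryl aldehyde to the benzylic alcohol is chemoselective.

Step 17
Reactants: 23 G1-methanol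
Product: 24 G1-methyl bromide
Conditions: CBr4, PPh3, CH2Cl2, 0 °C; used at once
Reagents that add atoms: carbon tetrabromide, BrC(Br)(Br)Br
Why: Appel bromination converts the primary benzylic alcohol to the bromide under neutral conditions that spare the acid-sensitive benzylic silyl ether.

Step 18
Reactants: 25 (S)-4-benzyl-1,3-oxazolidin-2-one; 26 pent-4-enoyl chloride
Product: 27 (S)-4-benzyl-3-(pent-4-enoyl)-1,3-oxazolidin-2-one
Conditions: Et3N, DMAP (cat.), CH2Cl2, 0 °C to rt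
Reagents that add atoms: none
Why: DMAP-catalysed N-acylation of the Evans auxiliary gives the imide.

Step 19
Reactants: 27 (S)-4-benzyl-3-(pent-4-enoyl)-1,3-oxazolidin-2-one; 24 G1-methyl bromide
Product: 29 (4S)-4-benzyl-3-[(2R)-2-(G1-methyl)pent-4-enoyl]-1,3-oxazolidin-2-one, via sodium enolate 28 (not isolated)
Conditions: NaN(SiMe3)2, THF, −78 °C; then 24, −78 to −30 °C
Reagents that add atoms: none
Why: Evans asymmetric alkylation: the chelated (Z)-sodium enolate is alkylated by the reactive benzylic bromide on the face opposite the auxiliary benzyl group, setting the 2R centre (the future lactone C4) with high diastereoselectivity.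

Step 20
Reactants: 29 (4S)-4-benzyl-3-[(2R)-2-(G1-methyl)pent-4-enoyl]-1,3-oxazolidin-2-one
Product: 30 (2R)-2-(G1-methyl)pent-4-en-1-ol
Conditions: LiBH4, MeOH (1 equiv), Et2O, 0 °C
Reagents that add atoms: none
Why: Reductive cleavage of the imide by borohydride at the exocyclic carbonyl frees the primary alcohol without touching the new stereocentre, and the auxiliary is recovered.

Step 21
Reactants: 30 (2R)-2-(G1-methyl)pent-4-en-1-ol
Product: 32 (4S)-4-(G1-methyl)oxolan-2-ol (lactol as anomer mixture), via γ-hydroxy aldehyde 31 (not isolated)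
Conditions: OsO4 (2 mol %), NaIO4 (4 equiv), 2,6-lutidine, dioxane/H2O, rt
Reagents that add atoms: osmium tetroxide, O=[Os](=O)(=O)=O; sodium periodate, [Na+].[O-]I(=O)(=O)=O
Why: Lemieux–Johnson oxidative cleavage of the terminal alkene gives a γ-hydroxy aldehyde that closes spontaneously to the five-membered lactol.

Step 22
Reactants: 32 (4S)-4-(G1-methyl)oxolan-2-ol
Product: 33 (4S)-4-(G1-methyl)oxolan-2-one (fragment 1)
Conditions: TEMPO (0.2 equiv), PhI(OAc)2 (1.5 equiv), CH2Cl2, rt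
Reagents that add atoms: none
Why: Oxoammonium (TEMPO) oxidation of the lactol gives the γ-lactone under neutral conditions that leave aryl ethers, silyl ethers and the C4 stereocentre alone.

**Union and endgame (steps 23–27)**

Step 23
Reactants: 33 (4S)-4-(G1-methyl)oxolan-2-one; 16 G2-carbaldehyde
Product: 35 (3R,4S)-3-[hydroxy(G2)methyl]-4-(G1-methyl)oxolan-2-one, via lithium enolate 34 (not isolated)
Conditions: LiN(i-Pr)2 (1.1 equiv), THF, −78 °C, 1 h; then 16, −78 °C; AcOH quench at −78 °C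
Reagents that add atoms: none
Why: Intermolecular aldol addition of the lactone enolate to the aryl aldehyde takes place anti to the C4 benzyl group and gives the 3,4-trans lactone, while the carbinol centre forms as an epimer mixture that is removed in step 25.

Step 24
Reactants: 35 (3R,4S)-3-[hydroxy(G2)methyl]-4-(G1-methyl)oxolan-2-one
Product: 36 (3R,4S)-3-[(phenoxycarbonothioyl)oxy(G2)methyl]-4-(G1-methyl)oxolan-2-one
Conditions: PhOC(S)Cl, pyridine, DMAP (cat.), CH2Cl2, 0 °C to rt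
Reagents that add atoms: O-phenyl chlorothionoformate, S=C(Cl)Oc1ccccc1
Why: Thioacylation with a weak amine base gives the thionocarbonate needed for Barton–McCombie deoxygenation without retro-aldol cleavage or elimination.

Step 25
Reactants: 36 (3R,4S)-3-[(phenoxycarbonothioyl)oxy(G2)methyl]-4-(G1-methyl)oxolan-2-one
Product: 37 (3S,4S)-3-(G2-methyl)-4-(G1-methyl)oxolan-2-one
Conditions: Bu3SnH (2 equiv), azobisisobutyronitrile (0.2 equiv), toluene, 90 °C
Reagents that add atoms: none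
Why: Barton–McCombie radical deoxygenation: stannyl radical adds to C=S, C–O fragmentation gives a benzylic radical that abstracts hydrogen from the stannane, so both carbinol epimers converge and C3 and C4 are untouched.

Step 26
Reactants: 37 (3S,4S)-3-(G2-methyl)-4-(G1-methyl)oxolan-2-one
Product: 38 (3S,4S)-3-{[(2R,3S)-2-[4-(benzyloxy)-3-methoxyphenyl]-3-(hydroxymethyl)-7-methoxy-2,3-dihydro-1-benzofuran-5-yl]methyl}-4-({4-(benzyloxy)-3-[(1S,2S)-1-[4-(benzyloxy)-3-methoxyphenyl]-1,3-dihydroxypropan-2-yl]-5-methoxyphenyl}methyl)oxolan-2-one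
Conditions: Bu4NF, AcOH (1:1, 6 equiv), THF, rt to 40 °C
Reagents that add atoms: none
Why: Fluoride desilylation removes all three silyl ethers, and the acetic acid buffer prevents lactone opening; the trans lactone is the thermodynamic isomer, so C3 is not at risk.

Step 27
Reactants: 38 (3S,4S)-3-{[(2R,3S)-2-[4-(benzyloxy)-3-methoxyphenyl]-3-(hydroxymethyl)-7-methoxy-2,3-dihydro-1-benzofuran-5-yl]methyl}-4-({4-(benzyloxy)-3-[(1S,2S)-1-[4-(benzyloxy)-3-methoxyphenyl]-1,3-dihydroxypropan-2-yl]-5-methoxyphenyl}methyl)oxolan-2-one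
Product: 39 (3S,4S)-3-{[(2R,3S)-2-(4-hydroxy-3-methoxyphenyl)-3-(hydroxymethyl)-7-methoxy-2,3-dihydro-1-benzofuran-5-yl]methyl}-4-({3-[(1S,2S)-1,3-dihydroxy-1-(4-hydroxy-3-methoxyphenyl)propan-2-yl]-4-hydroxy-5-methoxyphenyl}methyl)oxolan-2-one (CNP0199264.1)
Conditions: H2 (1 atm), Pd/C (10 wt % palladium on carbon), EtOAc/MeOH, rt, stopped after uptake of 3 equiv
Reagents that add atoms: none
Why: Catalytic hydrogenolysis of aryl benzyl ethers under neutral conditions is much faster than cleavage of the benzylic C–O bonds of the dihydrobenzofuran and the secondary carbinol, so the three phenols are freed without touching a stereocentre.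

**Compound list**
1 | 5-bromo-2-hydroxy-3-methoxybenzaldehyde | COc1cc(Br)cc(C=O)c1O | starting material
2 | 5-bromo-2-[(tert-butyldimethylsilyl)oxy]-3-methoxybenzaldehyde | COc1cc(Br)cc(C=O)c1O[Si](C)(C)C(C)(C)C | intermediate
3 | ethyl (E)-3-{5-bromo-2-[(tert-butyldimethylsilyl)oxy]-3-methoxyphenyl}prop-2-enoate | CCOC(=O)/C=C/c1cc(Br)cc(OC)c1O[Si](C)(C)C(C)(C)C | intermediate
4 | (E)-3-{5-bromo-2-[(tert-butyldimethylsilyl)oxy]-3-methoxyphenyl}prop-2-en-1-ol | OC/C=C/c1cc(Br)cc(OC)c1O[Si](C)(C)C(C)(C)C | intermediate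
5 | (E)-3-{5-bromo-2-[(tert-butyldimethylsilyl)oxy]-3-methoxyphenyl}prop-2-en-1-yl acetate | CC(=O)OC/C=C/c1cc(Br)cc(OC)c1O[Si](C)(C)C(C)(C)C | intermediate
6 | (E)-cinnamyl pinacol boronate of 5 | CC1(C)OB(C/C=C/c2cc(Br)cc(OC)c2O[Si](C)(C)C(C)(C)C)OC1(C)C | intermediate
7 | 4-(benzyloxy)-3-methoxybenzaldehyde | COc1cc(C=O)ccc1OCc1ccccc1 | starting material
8 | pinacol borate ester of 9 | COc1cc([C@@H](OB2OC(C)(C)C(C)(C)O2)[C@H](C=C)c2cc(Br)cc(OC)c2O[Si](C)(C)C(C)(C)C)ccc1OCc1ccccc1 | intermediate (not isolated)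
9 | (1S,2R)-1-[4-(benzyloxy)-3-methoxyphenyl]-2-{5-bromo-2-[(tert-butyldimethylsilyl)oxy]-3-methoxyphenyl}but-3-en-1-ol | COc1cc([C@@H](O)[C@H](C=C)c2cc(Br)cc(OC)c2O[Si](C)(C)C(C)(C)C)ccc1OCc1ccccc1 | intermediate
10 | (1S,2R)-1-[4-(benzyloxy)-3-methoxyphenyl]-2-(5-bromo-2-hydroxy-3-methoxyphenyl)but-3-en-1-ol | COc1cc([C@@H](O)[C@H](C=C)c2cc(Br)cc(OC)c2O)ccc1OCc1ccccc1 | intermediate
11 | (2R,3R)-2-[4-(benzyloxy)-3-methoxyphenyl]-5-bromo-3-ethenyl-7-methoxy-2,3-dihydro-1-benzofuran (trans) | Brc1cc(OC)c2c(c1)[C@@H](C=C)[C@H](c1ccc(OCc3ccccc3)c(OC)c1)O2 | intermediate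
12 | (2R,3R)-2-[4-(benzyloxy)-3-methoxyphenyl]-5-bromo-7-methoxy-2,3-dihydro-1-benzofuran-3-carbaldehyde | Brc1cc(OC)c2c(c1)[C@@H](C=O)[C@H](c1ccc(OCc3ccccc3)c(OC)c1)O2 | intermediate (not isolated)
13 | [(2R,3S)-2-[4-(benzyloxy)-3-methoxyphenyl]-5-bromo-7-methoxy-2,3-dihydro-1-benzofuran-3-yl]methanol | Brc1cc(OC)c2c(c1)[C@@H](CO)[C@H](c1ccc(OCc3ccccc3)c(OC)c1)O2 | intermediate
14 | G2 bromide | Brc1cc(OC)c2c(c1)[C@@H](CO[Si](C)(C)C(C)(C)C)[C@H](c1ccc(OCc3ccccc3)c(OC)c1)O2 | intermediate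
15 | G2-lithium | [Li]c1cc(OC)c2c(c1)[C@@H](CO[Si](C)(C)C(C)(C)C)[C@H](c1ccc(OCc3ccccc3)c(OC)c1)O2 | intermediate (not isolated)
16 | G2-carbaldehyde (fragment 2) | O=Cc1cc(OC)c2c(c1)[C@@H](CO[Si](C)(C)C(C)(C)C)[C@H](c1ccc(OCc3ccccc3)c(OC)c1)O2 | intermediate
17 | (1S,2R)-1-[4-(benzyloxy)-3-methoxyphenyl]-2-[2-(benzyloxy)-5-bromo-3-methoxyphenyl]but-3-en-1-ol | COc1cc([C@@H](O)[C@H](C=C)c2cc(Br)cc(OC)c2OCc2ccccc2)ccc1OCc1ccccc1 | intermediate
18 | (2R,3S)-3-[4-(benzyloxy)-3-methoxyphenyl]-2-[2-(benzyloxy)-5-bromo-3-methoxyphenyl]-3-hydroxypropanal | COc1cc([C@@H](O)[C@H](C=O)c2cc(Br)cc(OC)c2OCc2ccccc2)ccc1OCc1ccccc1 | intermediate (not isolated)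
19 | (1S,2S)-1-[4-(benzyloxy)-3-methoxyphenyl]-2-[2-(benzyloxy)-5-bromo-3-methoxyphenyl]propane-1,3-diol | COc1cc([C@@H](O)[C@H](CO)c2cc(Br)cc(OC)c2OCc2ccccc2)ccc1OCc1ccccc1 | intermediate
20 | G1 bromide | COc1cc([C@@H](O[Si](C)(C)C(C)(C)C)[C@H](CO[Si](C)(C)C(C)(C)C)c2cc(Br)cc(OC)c2OCc2ccccc2)ccc1OCc1ccccc1 | intermediate
21 | G1-lithium | COc1cc([C@@H](O[Si](C)(C)C(C)(C)C)[C@H](CO[Si](C)(C)C(C)(C)C)c2cc([Li])cc(OC)c2OCc2ccccc2)ccc1OCc1ccccc1 | intermediate (not isolated)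
22 | G1-carbaldehyde | COc1cc([C@@H](O[Si](C)(C)C(C)(C)C)[C@H](CO[Si](C)(C)C(C)(C)C)c2cc(C=O)cc(OC)c2OCc2ccccc2)ccc1OCc1ccccc1 | intermediate
23 | G1-methanol | COc1cc([C@@H](O[Si](C)(C)C(C)(C)C)[C@H](CO[Si](C)(C)C(C)(C)C)c2cc(CO)cc(OC)c2OCc2ccccc2)ccc1OCc1ccccc1 | intermediate
24 | G1-methyl bromide | COc1cc([C@@H](O[Si](C)(C)C(C)(C)C)[C@H](CO[Si](C)(C)C(C)(C)C)c2cc(CBr)cc(OC)c2OCc2ccccc2)ccc1OCc1ccccc1 | intermediate
25 | (S)-4-benzyl-1,3-oxazolidin-2-one | O=C1N[C@@H](Cc2ccccc2)CO1 | starting material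
26 | pent-4-enoyl chloride | C=CCCC(=O)Cl | starting material
27 | (S)-4-benzyl-3-(pent-4-enoyl)-1,3-oxazolidin-2-one | C=CCCC(=O)N1[C@@H](Cc2ccccc2)COC1=O | intermediate
28 | sodium (Z)-enolate of 27 | C=CC/C=C(\[O-])N1[C@@H](Cc2ccccc2)COC1=O.[Na+] | intermediate (not isolated)
29 | (4S)-4-benzyl-3-[(2R)-2-(G1-methyl)pent-4-enoyl]-1,3-oxazolidin-2-one | COc1cc([C@@H](O[Si](C)(C)C(C)(C)C)[C@H](CO[Si](C)(C)C(C)(C)C)c2cc(C[C@@H](CC=C)C(=O)N3[C@@H](Cc4ccccc4)COC3=O)cc(OC)c2OCc2ccccc2)ccc1OCc1ccccc1 | intermediate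
30 | (2R)-2-(G1-methyl)pent-4-en-1-ol | COc1cc([C@@H](O[Si](C)(C)C(C)(C)C)[C@H](CO[Si](C)(C)C(C)(C)C)c2cc(C[C@@H](CC=C)CO)cc(OC)c2OCc2ccccc2)ccc1OCc1ccccc1 | intermediate
31 | (3S)-3-(G1-methyl)-4-hydroxybutanal | COc1cc([C@@H](O[Si](C)(C)C(C)(C)C)[C@H](CO[Si](C)(C)C(C)(C)C)c2cc(C[C@@H](CC=O)CO)cc(OC)c2OCc2ccccc2)ccc1OCc1ccccc1 | intermediate (not isolated)
32 | (4S)-4-(G1-methyl)oxolan-2-ol (anomer mixture) | COc1cc([C@@H](O[Si](C)(C)C(C)(C)C)[C@H](CO[Si](C)(C)C(C)(C)C)c2cc(C[C@@H]3COC(O)C3)cc(OC)c2OCc2ccccc2)ccc1OCc1ccccc1 | intermediate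
33 | (4S)-4-(G1-methyl)oxolan-2-one (fragment 1) | COc1cc([C@@H](O[Si](C)(C)C(C)(C)C)[C@H](CO[Si](C)(C)C(C)(C)C)c2cc(C[C@@H]3COC(=O)C3)cc(OC)c2OCc2ccccc2)ccc1OCc1ccccc1 | intermediate
34 | lithium enolate of 33 | COc1cc([C@@H](O[Si](C)(C)C(C)(C)C)[C@H](CO[Si](C)(C)C(C)(C)C)c2cc(C[C@@H]3COC([O-])=C3)cc(OC)c2OCc2ccccc2)ccc1OCc1ccccc1.[Li+] | intermediate (not isolated)
35 | (3R,4S)-3-[hydroxy(G2)methyl]-4-(G1-methyl)oxolan-2-one (carbinol epimers) | COc1cc([C@@H](O[Si](C)(C)C(C)(C)C)[C@H](CO[Si](C)(C)C(C)(C)C)c2cc(C[C@@H]3COC(=O)[C@H]3C(O)c3cc(OC)c4c(c3)[C@@H](CO[Si](C)(C)C(C)(C)C)[C@H](c3ccc(OCc5ccccc5)c(OC)c3)O4)cc(OC)c2OCc2ccccc2)ccc1OCc1ccccc1 | intermediate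
36 | O-phenyl thionocarbonate of 35 | COc1cc([C@@H](O[Si](C)(C)C(C)(C)C)[C@H](CO[Si](C)(C)C(C)(C)C)c2cc(C[C@@H]3COC(=O)[C@H]3C(OC(=S)Oc6ccccc6)c3cc(OC)c4c(c3)[C@@H](CO[Si](C)(C)C(C)(C)C)[C@H](c3ccc(OCc5ccccc5)c(OC)c3)O4)cc(OC)c2OCc2ccccc2)ccc1OCc1ccccc1 | intermediate
37 | (3S,4S)-3-(G2-methyl)-4-(G1-methyl)oxolan-2-one | COc1cc([C@@H](O[Si](C)(C)C(C)(C)C)[C@H](CO[Si](C)(C)C(C)(C)C)c2cc(C[C@@H]3COC(=O)[C@H]3Cc3cc(OC)c4c(c3)[C@@H](CO[Si](C)(C)C(C)(C)C)[C@H](c3ccc(OCc5ccccc5)c(OC)c3)O4)cc(OC)c2OCc2ccccc2)ccc1OCc1ccccc1 | intermediate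
38 | tri-O-benzyl ether of the target | COc1cc([C@@H](O)[C@H](CO)c2cc(C[C@@H]3COC(=O)[C@H]3Cc3cc(OC)c4c(c3)[C@@H](CO)[C@H](c3ccc(OCc5ccccc5)c(OC)c3)O4)cc(OC)c2OCc2ccccc2)ccc1OCc1ccccc1 | intermediate
39 | CNP0199264.1 | COc1cc([C@@H](O)[C@H](CO)c2cc(C[C@@H]3COC(=O)[C@H]3Cc3cc(OC)c4c(c3)[C@@H](CO)[C@H](c3ccc(O)c(OC)c3)O4)cc(OC)c2O)ccc1O | target

**Step count and risks**
Total: 27 steps. Longest linear sequence: 22 steps (steps 1–7, 12–17, 19–27, from 1 to 39).

Step 6 is the least certain step. The boronate is hindered, the aldehyde is electron-rich, and both the rate and the enantioselectivity of the phosphoric-acid-catalysed cinnamylboration could fall short; the catalyst sense is assigned by analogy and would need confirming. It also depends on the boronate from step 5 surviving beside an aryl bromide. The fallback leaves boron chemistry and sets out from allylic alcohol 4. Appel bromination (CBr4, PPh3) gives the (E)-cinnamyl bromide F1. A catalytic asymmetric Nozaki–Hiyama–Kishi allylation of aldehyde 7 follows (CrCl2 10 mol %, a chiral 1,8-bis(oxazolinyl)carbazole ligand of the antipode that gives Si-face addition, Mn powder, Me3SiCl, i-Pr2NEt, THF, rt). Its chair allylchromium transition state gives the anti adduct as the trimethylsilyl ether F2. Bu4NF/AcOH then removes both silyl groups and the route is rejoined at phenol 10.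

Step 13 is the second risk. Ozone may attack the electron-rich rings, and the β-hydroxy-α-aryl aldehyde 18 can dehydrate or undergo retro-aldol cleavage before it is reduced. The fallback changes the protection order and the oxidant and sets out from 17. Silylation of the carbinol first (TBSOTf, 2,6-lutidine) gives the silyl ether F3. Lemieux–Johnson cleavage (OsO4 cat., NaIO4, 2,6-lutidine) gives the β-silyloxy aldehyde F4, which is reduced at once with NaBH4 to the primary alcohol F5. Silylation with TBSCl/imidazole brings the route back at 20.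

Step 25 is the third risk. The thionocarbonate sits β to the lactone carbonyl and may eliminate thermally to the arylidene lactone instead of being reduced. The fallback accepts the elimination and sets out from aldol adduct 35. MsCl/Et3N gives the mesylate F6, and DBU eliminates it to the (E)-arylidene lactone F7. Conjugate reduction with NaBH4/NiCl2·6H2O (MeOH/THF, 0 °C) gives 37 together with its cis C3 epimer F8. DBU in toluene at 80 °C equilibrates the cis epimer to the more stable trans lactone, and the route is rejoined at 37.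

**Further compounds**
F1 | step 6 | (E)-3-{5-bromo-2-[(tert-butyldimethylsilyl)oxy]-3-methoxyphenyl}prop-2-en-1-yl bromide | BrC/C=C/c1cc(Br)cc(OC)c1O[Si](C)(C)C(C)(C)C
F2 | step 6 | trimethylsilyl ether of 9 | COc1cc([C@@H](O[Si](C)(C)C)[C@H](C=C)c2cc(Br)cc(OC)c2O[Si](C)(C)C(C)(C)C)ccc1OCc1ccccc1
F3 | step 13 | (1S,2R)-1-[4-(benzyloxy)-3-methoxyphenyl]-2-[2-(benzyloxy)-5-bromo-3-methoxyphenyl]-1-[(tert-butyldimethylsilyl)oxy]but-3-ene | COc1cc([C@@H](O[Si](C)(C)C(C)(C)C)[C@H](C=C)c2cc(Br)cc(OC)c2OCc2ccccc2)ccc1OCc1ccccc1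
F4 | step 13 | (2R,3S)-3-[4-(benzyloxy)-3-methoxyphenyl]-2-[2-(benzyloxy)-5-bromo-3-methoxyphenyl]-3-[(tert-butyldimethylsilyl)oxy]propanal | COc1cc([C@@H](O[Si](C)(C)C(C)(C)C)[C@H](C=O)c2cc(Br)cc(OC)c2OCc2ccccc2)ccc1OCc1ccccc1
F5 | step 13 | (2S,3S)-3-[4-(benzyloxy)-3-methoxyphenyl]-2-[2-(benzyloxy)-5-bromo-3-methoxyphenyl]-3-[(tert-butyldimethylsilyl)oxy]propan-1-ol | COc1cc([C@@H](O[Si](C)(C)C(C)(C)C)[C@H](CO)c2cc(Br)cc(OC)c2OCc2ccccc2)ccc1OCc1ccccc1
F6 | step 25 | methanesulfonate of 35 | COc1cc([C@@H](O[Si](C)(C)C(C)(C)C)[C@H](CO[Si](C)(C)C(C)(C)C)c2cc(C[C@@H]3COC(=O)[C@H]3C(OS(C)(=O)=O)c3cc(OC)c4c(c3)[C@@H](CO[Si](C)(C)C(C)(C)C)[C@H](c3ccc(OCc5ccccc5)c(OC)c3)O4)cc(OC)c2OCc2ccccc2)ccc1OCc1ccccc1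
F7 | step 25 | (4S,E)-3-(G2-methylidene)-4-(G1-methyl)oxolan-2-one | COc1cc([C@@H](O[Si](C)(C)C(C)(C)C)[C@H](CO[Si](C)(C)C(C)(C)C)c2cc(C[C@@H]3COC(=O)/C3=C/c3cc(OC)c4c(c3)[C@@H](CO[Si](C)(C)C(C)(C)C)[C@H](c3ccc(OCc5ccccc5)c(OC)c3)O4)cc(OC)c2OCc2ccccc2)ccc1OCc1ccccc1
F8 | step 25 | (3R,4S)-3-(G2-methyl)-4-(G1-methyl)oxolan-2-one (cis epimer of 37) | COc1cc([C@@H](O[Si](C)(C)C(C)(C)C)[C@H](CO[Si](C)(C)C(C)(C)C)c2cc(C[C@@H]3COC(=O)[C@@H]3Cc3cc(OC)c4c(c3)[C@@H](CO[Si](C)(C)C(C)(C)C)[C@H](c3ccc(OCc5ccccc5)c(OC)c3)O4)cc(OC)c2OCc2ccccc2)ccc1OCc1ccccc1
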